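**Retrosynthetic overview**

1. Target ⇒ trans-diaxial addition of bromine (C1–Br, C2–Br) to the ring alkene of (4R,8R)-8,9-dibromo-p-menth-1-ene.
2. (4R,8R)-8,9-Dibromo-p-menth-1-ene ⇒ C3–C4 and C8–Br: cationic cyclisation of (3R,6E)-8-bromolinalool with HBr. The cyclohexene, the only ring, is closed here.
3. (3R,6E)-8-Bromolinalool ⇒ C9–Br by Appel bromination of (E)-8-hydroxylinalool ⇒ C9–O by SeO2 allylic oxidation of (R)-(−)-linalool, which supplies all ten carbons.
4. Feature used: the adjacent stereocentres C4 (ring CH) and C8 (side-chain CBr(CH3)CH2Br) are the two carbons of an (E)-trisubstituted alkene in an acyclic linalyl chain. The C9 bromine sits next to C8, where it can bridge that carbon and relay the incoming bromide to the face of the new C3–C4 bond.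

Key step: step 3

Atom labels: target (p-menthane) numbering is used for every compound, the acyclic ones included. C1 is the carbinol carbon of linalool and C7 its methyl; C2 and C3 are the vinyl CH and CH2; C6 and C5 are the chain CH2 groups; C4=C8 is the trisubstituted alkene; C9 is the methyl on C8 trans to the chain; C10 is the methyl cis to it. The target is (1S,2S,4R,8R).

Assumption: commercial (R)-(−)-linalool is taken to be of high enantiomeric purity, since the route cannot raise the enantiomeric purity above that of this starting material.

**Route**

Step 1
Reactants: 1 (R)-(−)-linalool; 2 selenium dioxide (catalytic); 3 tert-butyl hydroperoxide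
Product: 4 (2E,6R)-2,6-dimethylocta-2,7-diene-1,6-diol [(E)-8-hydroxylinalool]
Conditions: SeO2 (0.3 equiv), t-BuOOH (2 equiv, in decane), CH2Cl2, 0 °C → rt
Reagents that add atoms: tert-butyl hydroperoxide, CC(C)(C)OO (oxygen, relayed through selenium dioxide, O=[Se]=O)
Why: Riley allylic oxidation in its catalytic SeO2/t-BuOOH form (ene reaction, then [2,3]-sigmatropic shift) selects the electron-rich trisubstituted alkene and, by the usual (E)-rule, the methyl trans to the chain (C9), so the C4=C8 geometry needed later is fixed here; the vinyl group has no allylic hydrogen and the carbinol stereocentre is not involved.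

Step 2
Reactants: 4 (2E,6R)-2,6-dimethylocta-2,7-diene-1,6-diol; 5 carbon tetrabromide; 6 triphenylphosphine
Product: 7 (3R,6E)-8-bromo-3,7-dimethylocta-1,6-dien-3-ol [(E)-8-bromolinalool]
Conditions: CBr4 (1.15 equiv), PPh3 (1.2 equiv), CH2Cl2, −30 → 0 °C; used at once
Reagents that add atoms: carbon tetrabromide, BrC(Br)(Br)Br
Why: Appel reaction: the unhindered primary allylic hydroxyl is activated by the PPh3/CBr4 pair and displaced by bromide in an SN2 step without allylic shift, whereas the hindered tertiary hydroxyl should not react at low temperature, so the alkene geometry and the carbinol configuration are kept.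

Step 3
Reactants: 7 (3R,6E)-8-bromo-3,7-dimethylocta-1,6-dien-3-ol; 8 hydrogen bromide
Product: 11 (4R,8R)-8,9-dibromo-p-menth-1-ene [(4R)-4-[(2R)-1,2-dibromopropan-2-yl]-1-methylcyclohex-1-ene], via 8-bromolinalyl cation bromide 9 (not isolated), via side-chain bromiranium bromide 10 (not isolated)
Conditions: anhydrous HBr (2 equiv, dry CH2Cl2 solution), CH2Cl2 (0.02 M), −78 → −50 °C; cold NaHCO3 (aq) quench
Reagents that add atoms: hydrogen bromide, Br
Why: Proposed new method: HBr protonates the tertiary allylic hydroxyl of 7, water leaves, and the cisoid allyl cation of ion pair 9 attacks C4 of the (E)-C4=C8 alkene through its primary terminus C3, while the allylic C9–Br bond, which lies roughly perpendicular to that alkene, lets the bromine bridge C8 from the face opposite to the incoming carbon to give bromiranium ion 10, which bromide then opens at the tertiary C8 with inversion. The closest known reactions are the cyclisation of linalool and linalyl esters to α-terpinyl halides and α-terpineol under dry hydrogen halide or solvolysis, which transfers chirality in part, and substitutions of β-bromoalkyl derivatives that go with retention through bromonium ions; their combination on an 8-bromolinalyl substrate is not known. The cyclohexene ring is closed by forming C3–C4 in a six-membered closure that is exo to the C4=C8 alkene and endo to the allyl cation, whose C1–C2 bond becomes the ring alkene. C4 (R) is set by the helicity of the ion pair: the (R)-carbinol ionises in the anti,endo conformer with the chain folded over the allyl face opposite to the leaving water, and this helix must close before it unwinds or collapses to achiral primary allylic bromides. C8 (R) is set by the (E)-geometry of the alkene together with the anti-bridging and inverting opening, which place the new C–C and C–Br bonds on the same face of the former alkene. The step therefore needs ring closure to outrun ion-pair return and the opening of 10 to occur at C8 and not at C9; the low temperature and weakly polar medium, the tertiary character of C8 and the alkene geometry fixed in step 1 are relied on for this.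

Step 4
Reactants: 11 (4R,8R)-8,9-dibromo-p-menth-1-ene; 12 bromine
Product: 14 (1S,2S,4R)-1,2-dibromo-4-[(2R)-1,2-dibromopropan-2-yl]-1-methylcyclohexane, via ring bromonium bromide 13 (not isolated)
Conditions: Br2 (1.0 equiv), CH2Cl2, −78 °C, dark; Na2S2O3 (aq) work-up, crystallisation without heating
Reagents that add atoms: bromine, BrBr
Why: Electrophilic anti addition of bromine to the trisubstituted ring alkene: with the C4 side chain equatorial on the half-chair, bromonium ion 13 on the face anti to that side chain is opened by bromide at the tertiary C1 along the axial path, so the Markovnikov and Fürst–Plattner preferences coincide and give the trans-diaxial (1S,2S) dibromide, and a bromonium ion on the other face reaches the same diastereomer by axial opening at C2; C4 and C8 are not touched.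

**Compound list**

1 | (R)-(−)-linalool, (3R)-3,7-dimethylocta-1,6-dien-3-ol | C=C[C@](C)(O)CCC=C(C)C | starting material
2 | selenium dioxide | O=[Se]=O | starting material
3 | tert-butyl hydroperoxide | CC(C)(C)OO | starting material
4 | (2E,6R)-2,6-dimethylocta-2,7-diene-1,6-diol | C=C[C@](C)(O)CC/C=C(\C)CO | intermediate
5 | carbon tetrabromide | BrC(Br)(Br)Br | starting material
6 | triphenylphosphine | c1ccc(cc1)P(c1ccccc1)c1ccccc1 | starting material
7 | (3R,6E)-8-bromo-3,7-dimethylocta-1,6-dien-3-ol | C=C[C@](C)(O)CC/C=C(\C)CBr | intermediate
8 | hydrogen bromide | Br | starting material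
9 | (6E)-8-bromo-3,7-dimethylocta-1,6-dien-3-ylium bromide (allyl cation/bromide ion pair, reacting as the cisoid helical conformer) | C=C[C+](C)CC/C=C(\C)CBr.[Br-] | intermediate
10 | (2S)-2-methyl-2-[(1R)-4-methylcyclohex-3-en-1-yl]bromiran-1-ium bromide (bromine bridging C8 and C9) | C[C@@]2(C[Br+]2)[C@@H]1CCC(C)=CC1.[Br-] | intermediate
11 | (4R)-4-[(2R)-1,2-dibromopropan-2-yl]-1-methylcyclohex-1-ene | C[C@](Br)(CBr)[C@@H]1CCC(C)=CC1 | intermediate
12 | bromine | BrBr | starting material
13 | 1,2-bromonium bromide of 11 (bromine bridging C1 and C2 on the ring face trans to the C4 side chain, C1 methyl on the cis face) | C[C@](Br)(CBr)[C@@H]1CC[C@@]2(C)[Br+][C@H]2C1.[Br-] | intermediate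
14 | (1S,2S,4R)-1,2-dibromo-4-[(2R)-1,2-dibromopropan-2-yl]-1-methylcyclohexane | C[C@](Br)(CBr)[C@@H]1CC[C@](C)(Br)[C@@H](Br)C1 | target

**Step count**

Total steps: 4. Longest linear sequence: 4.

**Steps most likely to fail**

Step 3 (labelled step).
- What may go wrong: ionisation from the transoid rotamer or collapse of the ion pair to allylic dibromides may outrun ring closure. The helical ion pair may relax before closure, which erodes C4. Bromide may open ion 10 at C9 or capture an unbridged cation, which erodes C8. Excess HBr may add to the ring alkene.
- Fallback (known chemistry, chiral pool in place of cyclisation): it sets out from bromine 12, now used in two equivalents, and replaces compounds 1 to 11 by commercial (R)-(+)-limonene F1. Addition in CH2Cl2 at −78 °C should take the ring alkene first, giving the trans-diaxial (1S,2S,4R)-1,2-dibromo-p-menth-8-ene F2. Without isolation, F2 takes up the second equivalent at the isopropenyl group to give target 14 together with its C8 epimer (1S,2S,4R)-1,2-dibromo-4-[(2S)-1,2-dibromopropan-2-yl]-1-methylcyclohexane F3. C4 then comes securely from the chiral pool, but C8 is not controlled. Compound 14 would be separated from F3 by fractional crystallisation or preparative HPLC, and its C8 configuration proven by X-ray diffraction. The fallback comes back to the route at 14.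

Step 4.
- What may go wrong: the syn-face bromonium ion may open at C1 through a twist-boat and lead to the diequatorial (1R,2R) dibromide. Radical allylic bromination may compete. The diaxial dibromide may equilibrate thermally to the diequatorial one during isolation.
- Fallback (two-stage hydroxybromination and substitution): it sets out from 11. N-Bromosuccinimide in aqueous acetone at 0 °C should let water enter only at the tertiary C1, giving the trans-diaxial bromohydrin (1S,2S,4R)-2-bromo-4-[(2R)-1,2-dibromopropan-2-yl]-1-methylcyclohexan-1-ol F4. The tertiary hydroxyl is then exchanged for bromide with retention (HBr in acetic acid, 0 °C), since the anti-periplanar C2 bromine bridges C1 on ionisation and bromide re-enters axially at C1. The fallback comes back to the route at 14.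

Step 2.
- What may go wrong: the tertiary allylic hydroxyl may be activated or ionised by the phosphonium reagent or by traces of HBr. The product may close to a vinyl tetrahydrofuran by SN2′ attack of that hydroxyl on the allylic bromide, during reaction or chromatography.
- Fallback (activation and displacement separated, phosphine-free): it sets out from 4. Selective mesylation of the primary hydroxyl (MsCl, Et3N, THF, −45 °C) gives (2E,6R)-6-hydroxy-2,6-dimethylocta-2,7-dien-1-yl methanesulfonate F5. Without isolation, LiBr in THF at 0 °C displaces the mesylate under neutral conditions. After aqueous work-up only, crude 7 goes straight into step 3, which is where the fallback comes back to the route.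

**Further compounds**

F1 | step 3 | (R)-(+)-limonene, (4R)-1-methyl-4-(prop-1-en-2-yl)cyclohex-1-ene | CC(=C)[C@@H]1CCC(C)=CC1
F2 | step 3 | (1S,2S,4R)-1,2-dibromo-1-methyl-4-(prop-1-en-2-yl)cyclohexane | CC(=C)[C@@H]1CC[C@](C)(Br)[C@@H](Br)C1
F3 | step 3 | (1S,2S,4R)-1,2-dibromo-4-[(2S)-1,2-dibromopropan-2-yl]-1-methylcyclohexane | C[C@@](Br)(CBr)[C@@H]1CC[C@](C)(Br)[C@@H](Br)C1
F4 | step 4 | (1S,2S,4R)-2-bromo-4-[(2R)-1,2-dibromopropan-2-yl]-1-methylcyclohexan-1-ol | C[C@](Br)(CBr)[C@@H]1CC[C@](C)(O)[C@@H](Br)C1
F5 | step 2 | (2E,6R)-6-hydroxy-2,6-dimethylocta-2,7-dien-1-yl methanesulfonate | C=C[C@](C)(O)CC/C=C(\C)COS(C)(=O)=O
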